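**Strategy**

The side chain is disconnected between the vinyl carbon attached to C6 of the benzoquinone ring and the neighbouring oxygen-bearing carbinol carbon. The key step exploits this allylic C–O stereocentre: it is made as a C–B bond. A (+)-sparteine-controlled α-lithiated homoprenyl carbamate captures an α-aryl vinyl boronic ester; in the resulting boron ate complex the vinyl carbon shifts from boron to carbon with loss of the carbamate (Matteson-type 1,2-metallate rearrangement), and oxidation then turns C–B into C–OH. One flask thus joins both halves and sets the (S) centre. The quinone travels as a 1,2,4-trimethoxy-3-methylbenzene and is unveiled last with CAN, after angeloylation.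

Key step: step 6

Remark on the chemistry: the acyloxy-bearing carbon of the target is (S). s-BuLi/(−)-sparteine removes the pro-S proton of O-alkyl carbamates, and the sequence retention (borylation), inversion (1,2-shift), retention (oxidation) would then give the (R) alcohol here, so the commercially available (+)-sparteine is used.

**Route**

Step 1
Reactants: 1 3,5-dimethoxy-4-methylbenzaldehyde
Product: 2 2-bromo-3,5-dimethoxy-4-methylbenzaldehyde
Conditions: NBS (1.05 equiv), MeCN, 0 °C → rt
Reagents that add atoms: N-bromosuccinimide O=C1CCC(=O)N1Br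
Why: Electrophilic aromatic bromination; the two free ring positions are equivalent and each is ortho to one methoxy group and para to the other, so one monobromide should form, and the ionic conditions spare the benzylic methyl group.

Step 2
Reactants: 2 2-bromo-3,5-dimethoxy-4-methylbenzaldehyde
Product: 3 2,3,5-trimethoxy-4-methylbenzaldehyde
Conditions: NaOMe (4 equiv), CuBr (cat.), EtOAc (cat.), MeOH/DMF, 100 °C; dilute HCl work-up
Reagents that add atoms: sodium methoxide [Na+].[O-]C
Why: Ullmann-type copper-catalysed methoxylation of an aryl bromide, a reaction that tolerates bromides flanked by methoxy groups and is assisted by the ortho carbonyl group; the aldehyde has no α-hydrogen and is held reversibly as its hemiacetal in the medium.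

Step 3
Reactants: 3 2,3,5-trimethoxy-4-methylbenzaldehyde
Product: 4 1-ethynyl-2,3,5-trimethoxy-4-methylbenzene
Conditions: Ohira–Bestmann reagent (1.3 equiv), K2CO3, MeOH, 0 °C → rt
Reagents that add atoms: dimethyl (1-diazo-2-oxopropyl)phosphonate CC(=O)C(=[N+]=[N-])P(=O)(OC)OC
Why: Seyferth–Gilbert homologation in the Ohira–Bestmann variant, which converts non-enolisable aryl aldehydes into terminal alkynes under mild carbonate conditions.

Step 4
Reactants: 4 1-ethynyl-2,3,5-trimethoxy-4-methylbenzene
Product: 6 4,4,5,5-tetramethyl-2-[1-(2,3,5-trimethoxy-4-methylphenyl)ethenyl]-1,3,2-dioxaborolane, via α-vinylalane 5 (not isolated)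
Conditions: DIBAL-H (1.3 equiv), Ni(dppp)Cl2 (3 mol %), THF, 0 °C → rt; then MeOBpin (3 equiv), rt → 80 °C
Reagents that add atoms: 2-methoxy-4,4,5,5-tetramethyl-1,3,2-dioxaborolane COB1OC(C)(C)C(C)(C)O1
Why: Nickel-catalysed Markovnikov (α-selective) hydroalumination of an aryl acetylene places aluminium on the aryl-bearing carbon, and aluminium-to-boron transmetalation with the methoxyboronate then gives the 1,1-disubstituted vinyl boronic ester.

Step 5
Reactants: 7 4-methylpent-3-en-1-ol
Product: 8 4-methylpent-3-en-1-yl N,N-diisopropylcarbamate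
Conditions: i-Pr2NCOCl (1.1 equiv), Et3N, CH2Cl2, reflux
Reagents that add atoms: N,N-diisopropylcarbamoyl chloride CC(C)N(C(C)C)C(Cl)=O
Why: O-Carbamoylation (acyl substitution) of a primary alcohol gives the hindered carbamate that directs the α-lithiation and later serves as the leaving group.

Step 6
Reactants: 8 4-methylpent-3-en-1-yl N,N-diisopropylcarbamate; 6 4,4,5,5-tetramethyl-2-[1-(2,3,5-trimethoxy-4-methylphenyl)ethenyl]-1,3,2-dioxaborolane
Product: 12 (S)-6-methyl-2-(2,3,5-trimethoxy-4-methylphenyl)hepta-1,5-dien-3-ol, via (R)-α-lithio carbamate 9 (not isolated), via boron ate complex 10 (not isolated), via (S)-allylic boronic ester 11 (not isolated)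
Conditions: 8 (1.3 equiv), s-BuLi (1.25 equiv), (+)-sparteine (1.3 equiv), Et2O, −78 °C, 5 h; then 6 (1.0 equiv), −78 °C, 1 h; MgBr2·OEt2, −78 °C → reflux; then 2 M NaOH, 30% H2O2, THF, 0 °C → rt
Reagents that add atoms: hydrogen peroxide OO
Why: s-BuLi/(+)-sparteine removes the pro-R α-proton of 8 to give the configurationally stable organolithium 9, which adds to the boron of 6 with retention to form ate complex 10; on warming with MgBr2 the 1-arylvinyl group migrates from boron to carbon antiperiplanar to the departing carbamate (inversion), which forms the bond between the vinyl carbon and the carbinol carbon, and alkaline peroxide then replaces boron in 11 by OH with retention. The closest known reaction type is the lithiation–borylation of O-alkyl N,N-diisopropylcarbamates with alkenyl boronic esters, a reagent-controlled Matteson-type homologation followed by oxidation of the allylic boronic ester. No ring is closed. The single new stereocentre is controlled by the sparteine ligand alone, and the retention–inversion–retention sequence should translate (R)-9 into the (S) alcohol, because the vinyl group outranks the homoprenyl CH2. The step needs migration of the vinyl group in preference to a pinacol oxygen and no 1,3-borotropic shift of 11: sp2 groups migrate readily, MgBr2 promotes the shift at moderate temperature, and 11 is oxidised in the same flask.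

Step 7
Reactants: 12 (S)-6-methyl-2-(2,3,5-trimethoxy-4-methylphenyl)hepta-1,5-dien-3-ol; 13 angelic acid, (Z)-2-methylbut-2-enoic acid
Product: 14 (S)-6-methyl-2-(2,3,5-trimethoxy-4-methylphenyl)hepta-1,5-dien-3-yl (Z)-2-methylbut-2-enoate
Conditions: 13, 2,4,6-trichlorobenzoyl chloride, Et3N, toluene, rt; then 12, 80 °C (no DMAP)
Reagents that add atoms: none
Why: Yamaguchi-type mixed-anhydride esterification without a nucleophilic catalyst, which avoids the conjugate addition–elimination pathway that turns angelates into tiglates; acylation occurs at oxygen, so the stereocentre is untouched.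

Step 8
Reactants: 14 (S)-6-methyl-2-(2,3,5-trimethoxy-4-methylphenyl)hepta-1,5-dien-3-yl (Z)-2-methylbut-2-enoate
Product: 15 (S)-2-(5-methoxy-4-methyl-3,6-dioxocyclohexa-1,4-dien-1-yl)-6-methylhepta-1,5-dien-3-yl (Z)-2-methylbut-2-enoate
Conditions: CAN (2.5 equiv), MeCN/H2O, 0 °C, short reaction time
Reagents that add atoms: water O
Why: Oxidative demethylation of a 1,4-dimethoxyarene with cerium(IV) to the para-benzoquinone: water attacks the two para methoxy-bearing carbons of the arene radical cation, the third methoxy group is retained, and the electron-rich arene is oxidised well before the isolated alkenes or the ester.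

**Compound list**

1 | 3,5-dimethoxy-4-methylbenzaldehyde | O=Cc1cc(OC)c(C)c(OC)c1 | starting material
2 | 2-bromo-3,5-dimethoxy-4-methylbenzaldehyde | O=Cc1cc(OC)c(C)c(OC)c1Br | intermediate
3 | 2,3,5-trimethoxy-4-methylbenzaldehyde | O=Cc1cc(OC)c(C)c(OC)c1OC | intermediate
4 | 1-ethynyl-2,3,5-trimethoxy-4-methylbenzene | C#Cc1cc(OC)c(C)c(OC)c1OC | intermediate
5 | diisobutyl[1-(2,3,5-trimethoxy-4-methylphenyl)ethenyl]alane (not isolated) | C=C(c1cc(OC)c(C)c(OC)c1OC)[Al](CC(C)C)CC(C)C | intermediate
6 | 4,4,5,5-tetramethyl-2-[1-(2,3,5-trimethoxy-4-methylphenyl)ethenyl]-1,3,2-dioxaborolane | C=C(B1OC(C)(C)C(C)(C)O1)c1cc(OC)c(C)c(OC)c1OC | intermediate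
7 | 4-methylpent-3-en-1-ol | CC(C)=CCCO | starting material
8 | 4-methylpent-3-en-1-yl N,N-diisopropylcarbamate | CC(C)=CCCOC(=O)N(C(C)C)C(C)C | intermediate
9 | (R)-[1-(N,N-diisopropylcarbamoyloxy)-4-methylpent-3-en-1-yl]lithium, as its (+)-sparteine complex (not isolated) | CC(C)=CC[C@H](OC(=O)N(C(C)C)C(C)C)[Li] | intermediate
10 | lithium (R)-[1-(N,N-diisopropylcarbamoyloxy)-4-methylpent-3-en-1-yl][1-(2,3,5-trimethoxy-4-methylphenyl)ethenyl](pinacolato)borate (not isolated) | [Li+].CC(C)=CC[C@H](OC(=O)N(C(C)C)C(C)C)[B-]1(OC(C)(C)C(C)(C)O1)C(=C)c1cc(OC)c(C)c(OC)c1OC | intermediate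
11 | (S)-4,4,5,5-tetramethyl-2-[6-methyl-2-(2,3,5-trimethoxy-4-methylphenyl)hepta-1,5-dien-3-yl]-1,3,2-dioxaborolane (not isolated) | C=C(c1cc(OC)c(C)c(OC)c1OC)[C@H](CC=C(C)C)B1OC(C)(C)C(C)(C)O1 | intermediate
12 | (S)-6-methyl-2-(2,3,5-trimethoxy-4-methylphenyl)hepta-1,5-dien-3-ol | C=C(c1cc(OC)c(C)c(OC)c1OC)[C@H](CC=C(C)C)O | intermediate
13 | angelic acid, (Z)-2-methylbut-2-enoic acid | C/C=C(/C)C(=O)O | starting material
14 | (S)-6-methyl-2-(2,3,5-trimethoxy-4-methylphenyl)hepta-1,5-dien-3-yl (Z)-2-methylbut-2-enoate | C=C(c1cc(OC)c(C)c(OC)c1OC)[C@H](CC=C(C)C)OC(=O)/C(C)=C\C | intermediate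
15 | (S)-2-(5-methoxy-4-methyl-3,6-dioxocyclohexa-1,4-dien-1-yl)-6-methylhepta-1,5-dien-3-yl (Z)-2-methylbut-2-enoate | C=C(C1=CC(=O)C(C)=C(OC)C1=O)[C@H](CC=C(C)C)OC(=O)/C(C)=C\C | target

**Step count**

Total steps: 8. Longest linear sequence: 7 (steps 1–4, then 6–8); step 5 is the one-step side branch.

**Steps most likely to fail**

Step 6. The ate complex may form slowly or incompletely at the hindered α-aryl vinyl boron, the lithiated carbamate may decompose before capture, or the allylic boronic ester may undergo a borotropic shift before oxidation; each would lower yield or enantiopurity. The fallback sets out from 4 and 7 and comes back at 12. Alkyne 4 would be taken through the same nickel-catalysed hydroalumination but quenched with N-iodosuccinimide to give 1-(1-iodoethenyl)-2,3,5-trimethoxy-4-methylbenzene F1. Alcohol 7 would be oxidised with buffered Dess–Martin periodinane to 4-methylpent-3-enal F2. A Nozaki–Hiyama–Kishi coupling of F1 and F2 (CrCl2, cat. NiCl2, DMSO, rt) should give racemic 6-methyl-2-(2,3,5-trimethoxy-4-methylphenyl)hepta-1,5-dien-3-ol F3. Oxidation (Dess–Martin periodinane, NaHCO3) should give 6-methyl-2-(2,3,5-trimethoxy-4-methylphenyl)hepta-1,5-dien-3-one F4. A Corey–Bakshi–Shibata reduction of F4 with the (R)-methyl oxazaborolidine and catecholborane at −78 °C, in which the α-arylvinyl group acts as the large substituent, should then give 12.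

Step 2. Methoxide may attack the free aldehyde (hydride transfer or Cannizzaro-type loss), and reductive debromination may compete with C–O coupling at the doubly ortho-substituted carbon. The fallback sets out from 2 and comes back at 3. A Miyaura borylation (B2pin2, Pd(dppf)Cl2, KOAc, dioxane, 90 °C) should give 3,5-dimethoxy-4-methyl-2-(4,4,5,5-tetramethyl-1,3,2-dioxaborolan-2-yl)benzaldehyde F5. Oxidation of the C–B bond with N-methylmorpholine N-oxide, which spares the aldehyde, should give 2-hydroxy-3,5-dimethoxy-4-methylbenzaldehyde F6. O-Methylation (MeI, K2CO3, DMF) then gives 3.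

Step 4. Regiocontrol of the hydrometalation may be lost on this electron-rich ortho-methoxy aryl alkyne (aluminium delivered to the terminal carbon), or the acetylenic C–H may be aluminated instead. The fallback sets out from 3 and comes back at 6. Addition of MeMgBr to 3 should give racemic 1-(2,3,5-trimethoxy-4-methylphenyl)ethanol F7. Oxidation (Dess–Martin periodinane) should give 1-(2,3,5-trimethoxy-4-methylphenyl)ethanone F8. Enol triflation (KHMDS, PhNTf2, THF, −78 °C) should give 1-(2,3,5-trimethoxy-4-methylphenyl)ethenyl trifluoromethanesulfonate F9. A palladium-catalysed Miyaura borylation of F9 (B2pin2, PdCl2(PPh3)2, PPh3, KOPh, toluene, 50 °C) then gives 6.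

**Further compounds**

F1 | step 6 | 1-(1-iodoethenyl)-2,3,5-trimethoxy-4-methylbenzene | C=C(I)c1cc(OC)c(C)c(OC)c1OC
F2 | step 6 | 4-methylpent-3-enal | CC(C)=CCC=O
F3 | step 6 | racemic 6-methyl-2-(2,3,5-trimethoxy-4-methylphenyl)hepta-1,5-dien-3-ol | C=C(c1cc(OC)c(C)c(OC)c1OC)C(O)CC=C(C)C
F4 | step 6 | 6-methyl-2-(2,3,5-trimethoxy-4-methylphenyl)hepta-1,5-dien-3-one | C=C(c1cc(OC)c(C)c(OC)c1OC)C(=O)CC=C(C)C
F5 | step 2 | 3,5-dimethoxy-4-methyl-2-(4,4,5,5-tetramethyl-1,3,2-dioxaborolan-2-yl)benzaldehyde | O=Cc1cc(OC)c(C)c(OC)c1B1OC(C)(C)C(C)(C)O1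
F6 | step 2 | 2-hydroxy-3,5-dimethoxy-4-methylbenzaldehyde | O=Cc1cc(OC)c(C)c(OC)c1O
F7 | step 4 | racemic 1-(2,3,5-trimethoxy-4-methylphenyl)ethanol | CC(O)c1cc(OC)c(C)c(OC)c1OC
F8 | step 4 | 1-(2,3,5-trimethoxy-4-methylphenyl)ethanone | CC(=O)c1cc(OC)c(C)c(OC)c1OC
F9 | step 4 | 1-(2,3,5-trimethoxy-4-methylphenyl)ethenyl trifluoromethanesulfonate | C=C(OS(=O)(=O)C(F)(F)F)c1cc(OC)c(C)c(OC)c1OC
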